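Molar per minute is the unit of the reading that shows where a flask is heading: the slope of c_X between neighbouring readings, which falls as the flask nears its end.

| flask | G | L | X | time |
|---|---|---|---|---|
| oak | 0.600 M | 0.00600 M |  |  |
| cedar | 1.80 M | 0.00600 M |  |  |
| elm | 0.600 M | 0.00600 M | 0.300 M |  |
| alder | 0.600 M | 0.00900 M |  |  |
| maple | 0.200 M | 0.0180 M |  | 77 min |

| run | time / min | [X] / M |
|---|---|---|
| oak run | 5.9 | 0.058 |
| oak run | 18 | 0.154 |
| oak run | 34 | 0.257 |
| oak run | 54 | 0.338 |
| oak run | 77 | 0.397 |
| cedar run | 5.9 | 0.091 |
| cedar run | 18 | 0.275 |
| cedar run | 34 | 0.494 |
| cedar run | 54 | 0.714 |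
| cedar run | 77 | 0.923 |
| elm run | 5.9 | 0.354 |
| elm run | 18 | 0.441 |
| elm run | 34 | 0.536 |
| elm run | 54 | 0.615 |
| elm run | 77 | 0.675 |
| alder run | 5.9 | 0.091 |
| alder run | 18 | 0.228 |
| alder run | 34 | 0.349 |
| alder run | 54 | 0.430 |
| alder run | 77 | 0.480 |

(readings scatter by 0.003 M)

- Overall: G -> X, with L as catalyst.
- Constant volume, constant temperature.
- Bound and free are read together.
- An order is taken over about fifteen percent of the charge, up and down.

- the exponent of [G] in the starting rate at the charge of the oak run (at the point where two percent of the G have become X) (one fixed amount of X, the same in the runs compared)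
- the exponent of [L] in the starting rate at the charge of the oak run (at the point where two percent of the G have become X)
- X in the maple run at 77 min, as a share of the G charged

A rate constant tells how fast a step goes, but a step that can run back also has an end, where forward and back cancel, at a given temperature, at one share of X in G plus X. A catalyst changes how soon a flask gets there, not where the end lies, so a share read at one c_L can serve at another.

The alder run has gone furthest, to 80.0% of its G, so it is the run to read. Its slope falls from 0.00405 M min⁻¹ around c_X = 0.389 M to 0.00217 M min⁻¹ around 0.455 M. A straight line through these points reaches zero slope at 0.531 M. Divided by the G charged, that gives the end share 88.5%, the share of G plus X standing as X when the net rate is zero (the equilibrium conversion). It is a reading and carries the scatter of its readings. The elm run, with a different charge, gives 86.7% the same way.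

The same line gives the pace of approach in the alder run, 0.0286 min⁻¹: slope lost per molar of X gained. Reckoned in proportion to the L charged, this pace becomes 0.0573 min⁻¹ in the maple run, whose c_G starts at 0.200 M, close to the 0.211 M of G left in the alder run around the first of those slopes, though the maple run starts without X. Over 77 min the distance to the end then shrinks to 1.21% of its starting value, so this reckoning puts the maple run at 87.4% of its G.

The forecast puts the maple run lower, at 80% (range 70% to 89%), with orders of 0.85 in G and 1.25 in L and the judgement that “product inhibition is mild”.

The simulation gives orders of 0.60 in G and 1.2 in L, and 88.4% for the maple run.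

    L + G ⇌ LG, settled at all times (1.260 M⁻¹)
    LG ⇌ X + L (4.548 min⁻¹, 0.7140 M⁻¹ min⁻¹)
    L → Jy (0.01110 min⁻¹)
    L + Ek → Jy

X in the maple run at 77 min stands level with the end share of 88.5% read from the alder run. The loss of L to Jy makes no difference to X in the maple run at that time. In the elm run, the end share leaves 0.496 M of X to be made beyond the X charged. The 0.300 M made in the elm run by 49.4 min is 60.4% of that way.

The readings were computed with constants of no real substance, noise included.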